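Ring B is opened at C5–C6 and C9–C10 (drimane numbering). The key step exploits that the C6 carbonyl carbon and the C3 oxygen are linked through C4–C5, and that ring B is a cyclohexene (C7=C8) with C6 at the ketone oxidation level. An ester of the ring-A alcohol (S)-2,2,4-trimethylcyclohex-3-en-1-ol with a β,γ-unsaturated acid (C6–C9, C11) is converted to its dienyl ketene silyl acetal. One intramolecular Diels–Alder reaction then closes ring B and sets C5, C9 and C10 from the C3 carbinol. Unveiling the bridged silyl ketal gives the 7-ene-3,6-dione; C5 is inverted to the trans fusion and umbelliferone is attached last.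

Key step: step 7

Remark: drimane numbering is used for the bicyclic compounds (C1–C10 are the decalin carbons with C5 and C10 at the ring fusion, C4 carries the gem-dimethyl group, C11 is the CH2O carbon on C9, C12 the methyl on C8; ring A = C1–C5, C10; ring B = C5–C10). Compounds 1, 5 and 18 are taken to be commercially available.

Step 1
Reactants: 1 4-methylcyclohex-3-en-1-one
Product: 3 2,2,4-trimethylcyclohex-3-en-1-one, via 2,4-dimethylcyclohex-3-en-1-one 2 (not isolated)
Conditions: MeI (2.3 equiv), t-BuOK (2.2 equiv), t-BuOH/THF, 0 → 23 °C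
Reagents that add atoms: iodomethane CI
Why: Under equilibrating conditions the C2 hydrogens, which are both α to the carbonyl and allylic, are removed to give the extended dienolate, which should be C-methylated twice at its α-carbon with the alkene staying β,γ (deconjugative α,α-dialkylation of a dienolate); no stereocenter is formed.

Step 2
Reactants: 3 2,2,4-trimethylcyclohex-3-en-1-one
Product: 4 (S)-2,2,4-trimethylcyclohex-3-en-1-ol
Conditions: (R)-2-methyl-CBS-oxazaborolidine [(R)-1-methyl-3,3-diphenyltetrahydro-1H,3H-pyrrolo[1,2-c][1,3,2]oxazaborole] (20 mol %), catecholborane (1.5 equiv), toluene, −78 °C; aq. NaOH work-up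
Reagents that add atoms: none
Why: Corey–Bakshi–Shibata reduction, in which the quaternary C2 acts as the large and C6H2 as the small substituent, so the (R)-catalyst should deliver hydride to give the (S)-carbinol, while catecholborane does not hydroborate the trisubstituted alkene at this temperature.

Step 3
Reactants: 5 (E)-3-methylpent-2-en-4-yn-1-ol
Product: 6 (E)-tert-butyl[(3-methylpent-2-en-4-yn-1-yl)oxy]diphenylsilane
Conditions: t-BuPh2SiCl, imidazole, DMF, 23 °C
Reagents that add atoms: tert-butyl(chloro)diphenylsilane CC(C)(C)[Si](Cl)(c1ccccc1)c1ccccc1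
Why: Imidazole-promoted silylation of a primary alcohol (silyl ether formation), which leaves the E alkene untouched and gives a C11 oxygen that is a poor leaving group for the later enolate chemistry.

Step 4
Reactants: 6 (E)-tert-butyl[(3-methylpent-2-en-4-yn-1-yl)oxy]diphenylsilane
Product: 8 (E)-5-(tert-butyldiphenylsilyloxy)-3-methylpent-3-enal, via dienyl dicyclohexylborane 7 (not isolated)
Conditions: dicyclohexylborane (from BH3·SMe2 and cyclohexene), THF, 0 °C; then H2O2, pH 7 phosphate buffer, 0 °C
Reagents that add atoms: hydrogen peroxide OO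
Why: Brown hydroboration–oxidation, in which the bulky dialkylborane adds syn and anti-Markovnikov to the terminal alkyne only, and buffered oxidation gives a dienol that should ketonize by α-protonation to the β,γ-unsaturated aldehyde with the E alkene retained.

Step 5
Reactants: 8 (E)-5-(tert-butyldiphenylsilyloxy)-3-methylpent-3-enal
Product: 9 (E)-5-(tert-butyldiphenylsilyloxy)-3-methylpent-3-enoic acid
Conditions: NaClO2, NaH2PO4, 2-methyl-2-butene, t-BuOH/H2O, 0 °C
Reagents that add atoms: sodium chlorite [Na+].[O-]Cl=O
Why: Pinnick oxidation in a weakly acidic buffer should convert the aldehyde to the acid without moving the β,γ-alkene into conjugation or changing its geometry.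

Step 6
Reactants: 4 (S)-2,2,4-trimethylcyclohex-3-en-1-ol; 9 (E)-5-(tert-butyldiphenylsilyloxy)-3-methylpent-3-enoic acid
Product: 10 (S)-2,2,4-trimethylcyclohex-3-en-1-yl (E)-5-(tert-butyldiphenylsilyloxy)-3-methylpent-3-enoate
Conditions: EDC·HCl, DMAP (10 mol %), CH2Cl2, 0 → 23 °C
Reagents that add atoms: none
Why: Steglich-type carbodiimide esterification of the hindered secondary alcohol, in which the carbinol C–O bond is not broken, so the (S) centre is retained, and the low temperature limits isomerization of the β,γ-alkene.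

Step 7
Reactants: 10 (S)-2,2,4-trimethylcyclohex-3-en-1-yl (E)-5-(tert-butyldiphenylsilyloxy)-3-methylpent-3-enoate
Product: 12 (3S,5R,6S,9R,10S)-6-(tert-butyldimethylsilyloxy)-11-(tert-butyldiphenylsilyloxy)-3,6-epoxydrim-7-ene, via dienyl ketene silyl acetal 11 (not isolated)
Conditions: LiN(i-Pr)2 (1.2 equiv), THF, −78 °C; t-BuMe2SiCl, DMPU, −78 → 0 °C; then toluene, BHT (cat.), 140 °C, sealed tube; filtration through Et3N-deactivated silica
Reagents that add atoms: tert-butyl(chloro)dimethylsilane CC(C)(C)[Si](C)(C)Cl
Why: Kinetic deprotonation of the β,γ-unsaturated ester in THF (as in the Ireland–Claisen rearrangement) should give the enolate whose O-silylation places the ring-A oxygen cis to C8, and on heating this 1-alkoxy-1-silyloxy diene adds through its termini C6 and C9 across the C5=C10 alkene in a concerted suprafacial [4+2] cycloaddition. The closest known reaction type is the type 1 intramolecular Diels–Alder reaction of a 1,3,8-nonatriene, here with a ketene silyl acetal as the diene. Ring B closes as the six-membered [4+2] ring, and the five-membered C3–C4–C5–C6–O ring closes in the same event through the three-atom O–C3–C4 tether, which can only reach with the diene exo to ring A and the tether oxygen on the inside of the diene. C5 and C10 are set by suprafacial addition to the alkene face syn to the axial C3–O bond, so the C3 carbinol centre fixes the absolute configuration and C6 follows from the bridge; C9 is set by the E geometry of C8=C9, which puts C11 on the outside of the diene and therefore cis to the C10 methyl. The step needs regioselectivity (C6 to C5, C9 to C10), which the short tether enforces, and it must outrun silyl migration or retro-ene loss of the ketene acetal, which the rigid, proximate ring alkene and the gem-dimethyl group should favour.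

Step 8
Reactants: 12 (3S,5R,6S,9R,10S)-6-(tert-butyldimethylsilyloxy)-11-(tert-butyldiphenylsilyloxy)-3,6-epoxydrim-7-ene
Product: 14 (5R,9R,10S)-11-(tert-butyldiphenylsilyloxy)drim-7-ene-3,6-dione, via C3-hydroxy enone 13 (not isolated)
Conditions: CrO3, H2SO4, H2O/acetone, 0 °C
Reagents that add atoms: water O
Why: Aqueous acid should cleave the allylic silyl ketal to the hemiketal, whose open C3-hydroxy enone form is oxidized by chromic acid (Jones oxidation), draining the equilibrium to the cis-fused dione; C5, C9 and C10 are untouched and the auxiliary C3 centre is removed.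

Step 9
Reactants: 14 (5R,9R,10S)-11-(tert-butyldiphenylsilyloxy)drim-7-ene-3,6-dione
Product: 16 (5S,9R,10S)-11-(tert-butyldiphenylsilyloxy)drim-7-ene-3,6-dione, via dilithium bis-enolate 15 (not isolated)
Conditions: LiN(i-Pr)2 (2.4 equiv), THF, −78 → −40 °C; then AcOH, THF, −78 °C
Reagents that add atoms: none
Why: After enolization of the C3 ketone, kinetic α′-deprotonation by the lithium amide should give the cross-conjugated C5=C6 enolate without touching C9, and kinetic protonation at C5 should occur on the face anti to the axial C10 methyl, which gives the trans ring fusion (epimerization through a kinetic enolate).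

Step 10
Reactants: 16 (5S,9R,10S)-11-(tert-butyldiphenylsilyloxy)drim-7-ene-3,6-dione
Product: 17 (5S,9R,10S)-11-hydroxydrim-7-ene-3,6-dione
Conditions: HF·pyridine, pyridine/THF, 0 → 23 °C
Reagents that add atoms: none
Why: Fluoride cleavage of the silyl ether under non-basic conditions, so the base-sensitive δ-hydroxy enone should be neither epimerized at C5 or C9 nor dehydrated.

Step 11
Reactants: 17 (5S,9R,10S)-11-hydroxydrim-7-ene-3,6-dione; 18 umbelliferone (7-hydroxy-2H-chromen-2-one)
Product: 19 epi-conferdione, 7-{[(5S,9R,10S)-3,6-dioxodrim-7-en-11-yl]oxy}-2H-chromen-2-one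
Conditions: PPh3, diisopropyl azodicarboxylate, THF, 0 → 23 °C
Reagents that add atoms: none
Why: Mitsunobu etherification, in which the acidic phenol (pKa about 8) should displace the alkoxyphosphonium group at the primary C11 by SN2; no stereocenter is involved and the neutral conditions leave C5 and C9 intact.

Compound list
1 | 4-methylcyclohex-3-en-1-one | CC1=CCC(=O)CC1 | starting material
2 | 2,4-dimethylcyclohex-3-en-1-one (racemic; not isolated) | CC1=CC(C)C(=O)CC1 | intermediate
3 | 2,2,4-trimethylcyclohex-3-en-1-one | CC1=CC(C)(C)C(=O)CC1 | intermediate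
4 | (S)-2,2,4-trimethylcyclohex-3-en-1-ol | O[C@H]1CCC(C)=CC1(C)C | intermediate
5 | (E)-3-methylpent-2-en-4-yn-1-ol | C#C/C(C)=C/CO | starting material
6 | (E)-tert-butyl[(3-methylpent-2-en-4-yn-1-yl)oxy]diphenylsilane | C#C/C(C)=C/CO[Si](c1ccccc1)(c1ccccc1)C(C)(C)C | intermediate
7 | dicyclohexyl[(1E,3E)-5-(tert-butyldiphenylsilyloxy)-3-methylpenta-1,3-dien-1-yl]borane (not isolated) | C1CCCCC1B(C1CCCCC1)/C=C/C(C)=C/CO[Si](c1ccccc1)(c1ccccc1)C(C)(C)C | intermediate
8 | (E)-5-(tert-butyldiphenylsilyloxy)-3-methylpent-3-enal | O=CC/C(C)=C/CO[Si](c1ccccc1)(c1ccccc1)C(C)(C)C | intermediate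
9 | (E)-5-(tert-butyldiphenylsilyloxy)-3-methylpent-3-enoic acid | OC(=O)C/C(C)=C/CO[Si](c1ccccc1)(c1ccccc1)C(C)(C)C | intermediate
10 | (S)-2,2,4-trimethylcyclohex-3-en-1-yl (E)-5-(tert-butyldiphenylsilyloxy)-3-methylpent-3-enoate | O=C(C/C(C)=C/CO[Si](c1ccccc1)(c1ccccc1)C(C)(C)C)O[C@H]1CCC(C)=CC1(C)C | intermediate
11 | tert-butyl{[(1E,3E)-5-(tert-butyldiphenylsilyloxy)-3-methyl-1-{[(S)-2,2,4-trimethylcyclohex-3-en-1-yl]oxy}penta-1,3-dien-1-yl]oxy}dimethylsilane (ring-A oxygen cis to C8; not isolated) | CC(C)(C)[Si](C)(C)O/C(O[C@H]1CCC(C)=CC1(C)C)=C/C(C)=C/CO[Si](c1ccccc1)(c1ccccc1)C(C)(C)C | intermediate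
12 | (3S,5R,6S,9R,10S)-6-(tert-butyldimethylsilyloxy)-11-(tert-butyldiphenylsilyloxy)-3,6-epoxydrim-7-ene (cis-fused bridged silyl ketal; oxygen bridge and ring B on the face opposite to the C10 methyl, C11 cis to the C10 methyl) | CC1=C[C@@]2(O[Si](C)(C)C(C)(C)C)O[C@H]3CC[C@]([C@@H]1CO[Si](c1ccccc1)(c1ccccc1)C(C)(C)C)(C)[C@@H]2C3(C)C | intermediate
13 | (3S,5R,9R,10S)-11-(tert-butyldiphenylsilyloxy)-3-hydroxydrim-7-en-6-one (cis-fused; in equilibrium with its 3,6-hemiketal; not isolated) | CC1=CC(=O)[C@H]2C(C)(C)[C@@H](O)CC[C@@]2(C)[C@@H]1CO[Si](c1ccccc1)(c1ccccc1)C(C)(C)C | intermediate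
14 | (5R,9R,10S)-11-(tert-butyldiphenylsilyloxy)drim-7-ene-3,6-dione (cis-fused, 5-H syn to the C10 methyl) | CC1=CC(=O)[C@H]2C(C)(C)C(=O)CC[C@@]2(C)[C@@H]1CO[Si](c1ccccc1)(c1ccccc1)C(C)(C)C | intermediate
15 | dilithium (9R,10S)-11-(tert-butyldiphenylsilyloxy)drima-2,5,7-triene-3,6-diolate (not isolated) | [Li+].[Li+].CC1=CC([O-])=C2C(C)(C)C([O-])=CC[C@@]2(C)[C@@H]1CO[Si](c1ccccc1)(c1ccccc1)C(C)(C)C | intermediate
16 | (5S,9R,10S)-11-(tert-butyldiphenylsilyloxy)drim-7-ene-3,6-dione (trans-fused) | CC1=CC(=O)[C@@H]2C(C)(C)C(=O)CC[C@@]2(C)[C@@H]1CO[Si](c1ccccc1)(c1ccccc1)C(C)(C)C | intermediate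
17 | (5S,9R,10S)-11-hydroxydrim-7-ene-3,6-dione | CC1=CC(=O)[C@@H]2C(C)(C)C(=O)CC[C@@]2(C)[C@@H]1CO | intermediate
18 | umbelliferone (7-hydroxy-2H-chromen-2-one) | Oc1ccc2ccc(=O)oc2c1 | starting material
19 | epi-conferdione, 7-{[(1R,4aS,8aS)-2,5,5,8a-tetramethyl-4,6-dioxo-1,4,4a,5,6,7,8,8a-octahydronaphthalen-1-yl]methoxy}-2H-chromen-2-one | CC1=CC(=O)[C@@H]2C(C)(C)C(=O)CC[C@@]2(C)[C@@H]1COc1ccc2ccc(=O)oc2c1 | target

Total step count: 11. Longest linear sequence: 9 steps (steps 3–11, from 5 to 19).

Steps most likely to fail

Step 7. The cycloaddition onto the unactivated, trisubstituted C5=C10 alkene may be slower than O-to-C silyl migration or retro-ene fragmentation of the ketene silyl acetal. Enolization may also give the acetal isomer with the ring-A oxygen trans to C8, which cannot reach the alkene. The fallback uses a silicon-free, thermally robust diene that equilibrates its geometry, made by amide acetal exchange as in the Eschenmoser–Claisen rearrangement. It sets out from acid 9 and alcohol 4. Acid 9 is coupled with dimethylamine to the N,N-dimethylamide F1, which is O-methylated with Me3OBF4 and treated with NaOMe to give the amide dimethyl acetal F2. Heating F2 with 4 in xylene at 140–160 °C should exchange methanol for the ring-A alcohol and eliminate methanol to the ketene N,O-acetal F3, whose intramolecular Diels–Alder reaction should give the N,O-ketal cycloadduct F4. Dilute aqueous acid should then release dimethylamine and give hydroxy enone 13, where the fallback comes back to the route (chromic acid oxidation to 14 as in step 8).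

Step 9. Deprotonation at the hindered ring-fusion C5–H, which is flanked by two quaternary carbons, may be slower than γ-deprotonation of the enone; that would scramble C9 or expel the C11 silyloxide. The fallback replaces the hard amide base by soft enolization. From 14, Me3SiOTf and Et3N in CH2Cl2 at 0 °C should give the bis(trimethylsilyl) dienol ether F5, with the tetrasubstituted C5=C6 enol ether favoured. After isolation, protodesilylation with dilute HCl in THF at −78 °C should protonate C5 anti to the C10 methyl and return to the route at 16.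

Step 11. The alkoxyphosphonium ion at the β-branched C11 may lose the γ-hydrogen at C9, eliminating toward the exocyclic dienone, faster than it is displaced by the phenol. The fallback uses a preformed sulfonate and a weakly basic phenoxide. From 17, Tf2O and 2,6-di-tert-butyl-4-methylpyridine in CH2Cl2 at −78 °C should give the triflate F6. Displacement at −20 °C in MeCN by the tetrabutylammonium salt of umbelliferone 18 should return to the route at 19.

Further compounds
F1 | step 7 | (E)-5-(tert-butyldiphenylsilyloxy)-N,N,3-trimethylpent-3-enamide | CN(C)C(=O)C/C(C)=C/CO[Si](c1ccccc1)(c1ccccc1)C(C)(C)C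
F2 | step 7 | (E)-5-(tert-butyldiphenylsilyloxy)-1,1-dimethoxy-N,N,3-trimethylpent-3-en-1-amine | CN(C)C(OC)(OC)C/C(C)=C/CO[Si](c1ccccc1)(c1ccccc1)C(C)(C)C
F3 | step 7 | (1Z,3E)-5-(tert-butyldiphenylsilyloxy)-N,N,3-trimethyl-1-{[(S)-2,2,4-trimethylcyclohex-3-en-1-yl]oxy}penta-1,3-dien-1-amine (ring-A oxygen cis to C8) | CN(C)/C(O[C@H]1CCC(C)=CC1(C)C)=C/C(C)=C/CO[Si](c1ccccc1)(c1ccccc1)C(C)(C)C
F4 | step 7 | (3S,5R,9R,10S)-11-(tert-butyldiphenylsilyloxy)-6-(dimethylamino)-3,6-epoxydrim-7-ene (cis-fused bridged N,O-ketal) | CC1=C[C@@]2(N(C)C)O[C@H]3CC[C@]([C@@H]1CO[Si](c1ccccc1)(c1ccccc1)C(C)(C)C)(C)[C@@H]2C3(C)C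
F5 | step 9 | (9R,10S)-11-(tert-butyldiphenylsilyloxy)-3,6-bis(trimethylsilyloxy)drima-2,5,7-triene | CC1=CC(O[Si](C)(C)C)=C2C(C)(C)C(O[Si](C)(C)C)=CC[C@@]2(C)[C@@H]1CO[Si](c1ccccc1)(c1ccccc1)C(C)(C)C
F6 | step 11 | [(5S,9R,10S)-3,6-dioxodrim-7-en-11-yl] trifluoromethanesulfonate | CC1=CC(=O)[C@@H]2C(C)(C)C(=O)CC[C@@]2(C)[C@@H]1COS(=O)(=O)C(F)(F)F
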